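**The clearing rate.** Take the four flasks as they stand and ask of each what share of its open intermediate turns into product per hour.

| setting | alder | elm | birch | larch |
|---|---|---|---|---|
| substrate | 11 mM | 11 mM | 11 mM (fed, over 8.0 h) | 11 mM (in portions, 2, over 8.0 h) |
| reagent | 27.5 mM (fed, over 8.0 h) | 27.5 mM | 27.5 mM | 27.5 mM |
| free catalyst | 0.22 mM | 0.22 mM | 0.22 mM | 0.22 mM |
| second catalyst | 1.1 mM | 1.1 mM | 1.1 mM | 1.1 mM |
| impurity | 0.20 mM | 0.20 mM | 0.20 mM | 0.20 mM |
| time | 10 h | 10 h | 10 h | 10 h |
| remark | all else is in the flask from the start; the feed brings no volume worth counting | everything together at the start | all else is in the flask from the start; the feed brings no volume worth counting | first portion at the start, last at 8.0 h |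

    second catalyst + open intermediate ⇌ catalyst intermediate (K1 = 41 /M, k1 = 190 /M/h)
    reagent + catalyst intermediate → second catalyst + product (k2 = 290 /M/h)
    second catalyst + impurity → spent catalyst (k3 = 5800 /M/h)
    substrate + free catalyst → free catalyst + open intermediate (k4 = 16000 /M/h)

1. which flask leads in amount of product, in percent of the substrate charged ("all alike" within 1.5 percentage points) (alder / elm / birch / larch / all alike)
2. how much product is there at the end, in percent of the substrate charged: alder
3. how much product is there at the end, in percent of the substrate charged: elm
4. how much product is there at the end, in percent of the substrate charged: birch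
5. how much product is there at the end, in percent of the substrate charged: larch

**Two quick steps.** Free catalyst opens substrate at 3.52 /h and second catalyst meets impurity at 6.38 /h, both faster than the 0.209 /h at which second catalyst takes up open intermediate. So we count substrate as open intermediate on arrival, and live second catalyst, free and bound forms together, as 0.900 mM.

**First round.** Catalyst intermediate falls back at 4.63 /h or, with reagent as charged, meets reagent at 7.98 /h, so 63.2% goes forward. The clearing rate, a pseudo-first-order constant, is the uptake constant times the live second catalyst times that share: 0.108 /h. Elm would then hold 66.1% product at the end.

**Second round.** We put that answer back. Elm's reagent averages about 23.9 mM and its open intermediate about 7.36 mM, which also keeps some second catalyst bound. Adding the uptake 1.40 /h to the two exits, the clearing rate becomes 0.0914 /h, and elm gives 59.9%.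

**Later arrivals.** With elm's rate held, birch's substrate clears from its own arrival, and averaging over the feed gives 40.9%. In larch, half of the substrate has 10 h and the other half 2.00 h, giving 38.3%.

**The weak link.** Elm's reagent figure does not fit alder, whose reagent averages about 13.2 mM. Reforged, with elm's open intermediate kept, alder's rate is 0.0664 /h, lower than elm's, and its product 48.5%. We commit to elm leading.

**The result.** The forecast, calling the rate “roughly first order in open intermediate”, gave alder 46%, elm 57%, birch 40% and larch 37%, with elm ahead. The simulation gives, in the same order, 46.7%, 58.4%, 39.8% and 37.5%, with elm ahead.

**What stands.** In elm, substrate's half-life by the opening step at 0.197 h was 0.20 h, while our clearing rate gives open intermediate an estimated half-life of 7.59 h, longer. At 10.0 h elm held, in percent of the substrate charged, 0% substrate, 41.0% open intermediate and 58.4% product.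

**Second flask.** Take a flask like elm with 19 mM substrate. The same reckoning gives reagent near 21.8 mM, open intermediate near 13.3 mM, a clearing rate of 0.0802 /h, lower than elm's, and 55.2% product. That flask gives 53.6% of its own substrate charged.

Its constants belong to no real substance; no experiment stands behind them.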